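(The earlier runs and the new flask are calculated with made-up constants, and the scatter is random.)

What should I change in the next flask to have more target at 2.0 min: the catalyst, the way the solid dissolves, or the gas transfer?

all flasks: gas phase 43 mM (held); added ligand 2.1 mM
- green: solid substrate 0.49 M; catalyst 3.5 mM; run made earlier
- violet: solid substrate 0.77 M; catalyst 3.5 mM; run made earlier
- blue: solid substrate 0.35 M; catalyst 7 mM; run made earlier
- flask: solid substrate 0.35 M; catalyst 3.5 mM; time 2.0 min

| run | time / s | target / % | solid substrate / % |
|---|---|---|---|
| green | 10.0 | 1.2 | 90.4 |
| green | 20.0 | 2.2 | 80.9 |
| green | 30.0 | 3.8 | 75.2 |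
| green | 50.0 | 7.7 | 67.1 |
| green | 80.0 | 15.7 | 56.9 |
| green | 90.0 | 17.1 | 52.5 |
| violet | 10.0 | 0 | 93.6 |
| violet | 12.0 | 1.4 | 91.8 |
| violet | 20.0 | 0 | 87.0 |
| violet | 40.0 | 5.1 | 81.2 |
| violet | 60.0 | 7.5 | 77.7 |
| violet | 90.0 | 12.4 | 69.2 |
| blue | 10.0 | 2.8 | 86.3 |
| blue | 25.0 | 11.7 | 68.4 |
| blue | 40.0 | 20.0 | 57.1 |
| blue | 60.0 | 33.5 | 39.5 |
| blue | 90.0 | 49.5 | 13.4 |

(readings scatter by 1 percentage point)

- in percentages every species weighs as the solid substrate in it: one side product counts as two
- as a solid, counted per litre of solution: solid substrate
- at the start none of the gas is dissolved
- steps under discussion: solid substrate <-> starting material; starting material + dissolved gas + catalyst -> catalyst + target; gas phase <-> dissolved gas; catalyst + added ligand <-> idle complex; starting material + target -> side product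
- at the start none of the solid substrate is in solution

- the target standing at 2.0 min, as a percentage of the solid substrate charged
- concentration of dissolved gas in solution at 1.0 min, in percent of saturation
- the change that raises the amount of target at 2.0 min, in percent of the solid substrate charged most ("none" if none brings more than 2 percentage points) (north-east / south-east / east / north / none)
- amount of target at 2.0 min, in percent of the solid substrate charged, after east

- north-east: doubling the amount of catalyst, all else as stated
- south-east: doubling the dissolution coefficient of the solid substrate, all else as stated
- east: doubling the solubility of the solid substrate, all else as stated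
- north: doubling the transfer coefficient of the gas phase, all else as stated

I decided by one number read from the runs. On the straight stretch of the green run, between 50.0 s and 90.0 s, target rose by 0.197 min⁻¹. This is the pace, the target made per minute on that stretch, counted as a fraction of this flask's charge. The violet run, with a larger charge of solid substrate, gives 0.193 min⁻¹, so the two readings are alike: a zero-order stretch in the charge. The blue run, with this flask's charge and twice the catalyst, gives 0.374 min⁻¹, which is twice the green pace.

So I kept the charge and meant to double the catalyst. Extending the green line back gives a lag of 17.2 s. My reckoning for the flask was therefore 33.8%, and 64.1% with doubled catalyst.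

The forecast stood at 33% (29% to 37%), with 75% for the gas, 41% after east, and north-east as best change: “Rate barely depends on charge or dissolved substrate”.

The flask gave 33.8%, 91.3% for the gas, 42.2% after east, and north-east as best, worth 27 percentage points.

    solid substrate ⇌ starting material, rate k1*(cs1 - [starting material]) while solid is left; crystals form when [starting material] > cs1 (solubility = 0.150 M, k = 0.0410 s⁻¹)
    starting material + dissolved gas + catalyst → catalyst + target (k = 170 L² mol⁻² s⁻¹)
    gas phase ⇌ dissolved gas, rate k3*(csat - [dissolved gas]) (kL = 0.400 s⁻¹)
    catalyst + added ligand ⇌ idle complex, settled at all times (K = 770 L mol⁻¹)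
    starting material + target → side product (k = 0.0560 L mol⁻¹ s⁻¹)

The forecast and the flask part on the gas: dissolved gas stood at 91.3% at 1.0 min, above the forecast's 75%. From 1.00 min to 2.0 min the flask gained 0.166 min⁻¹, below the pace. Part of what keeps the target of this flask down at 2.0 min is the pairing of catalyst with added ligand, together with the length of the run: the idle complex held 37.6% of the catalyst charged, the run without that pairing gives 47.7% against 33.8%, and the run ten times as long gives 47.2%.

For the neighbour charged with 0.14 M of solid substrate, the pace rescaled to that charge gives 84.5%. The computed neighbour gives 60.4%, with solid substrate at 0%, starting material at 15.5% and side product at 24.1%.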